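Ring B of the target (C1–C2–C3=C4–C4a–C8a) is a naphthalene ring that has taken up an aryl group at C1 and a hydrogen at C2. The route therefore rests on the bond from C1 to the 3,4-dimethoxyphenyl ring and builds a flat 6,7,8-trimethoxynaphthalene first, with a chiral oxazoline on C2 and a silylated CH2OH group on C3. Addition of 3,4-dimethoxyphenyllithium to C1 of this arene joins the two halves, dearomatises ring B, sets C1 and C2, and leaves C3=C4 where the target has it. The oxazoline carbon then becomes the CH2OH carbon on C2.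

Key step: step 5

Remark on locants: C1 to C8a are those of the dihydronaphthalene core of the target and are kept for all bicyclic compounds.
Assumption: the aryl group is taken to enter anti to the C4 tert-butyl group of the lithium-bound oxazoline in the conformer with N syn to C1, so the (4R) auxiliary gives 1R; if the sense proves opposite, (S)-tert-leucinol is used in step 2 and nothing else changes.

Step 1
Reactants: 1 2-bromo-3,4,5-trimethoxybenzaldehyde; 2 monomethyl itaconate (4-methoxy-2-methylidene-4-oxobutanoic acid)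
Product: 4 6,7,8-trimethoxy-3-(methoxycarbonyl)naphthalene-2-carboxylic acid, via Heck product 3 (not isolated)
Conditions: Pd(OAc)2 (5 mol %), P(o-tol)3 (12 mol %), Et3N, DMF, 4 Å MS, 100 °C; then DBU (cat.), 100 °C; 1 M HCl work-up
Reagents that add atoms: none
Why: A Mizoroki–Heck arylation of the itaconate =CH2 terminus gives the (E)-arylidene succinate 3, whose doubly activated CH2 then undergoes an intramolecular aldol condensation with the ortho formyl group; aromatisation is the sink, and the free acid (C2) and the methyl ester (C3) come out differentiated.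

Step 2
Reactants: 4 6,7,8-trimethoxy-3-(methoxycarbonyl)naphthalene-2-carboxylic acid; 5 (R)-tert-leucinol
Product: 8 2-[(4R)-4-tert-butyl-4,5-dihydrooxazol-2-yl]-3-(methoxycarbonyl)-6,7,8-trimethoxynaphthalene, via acyl fluoride 6 (not isolated), via hydroxy amide 7 (not isolated)
Conditions: Deoxo-Fluor (1.1 equiv), iPr2NEt, CH2Cl2, 0 °C; 5; then Deoxo-Fluor (1.1 equiv), −20 °C
Reagents that add atoms: none
Why: This is the one-flask sequence of acyl fluoride formation, N-acylation and cyclodehydration of a β-hydroxy amide (amide oxygen displaces the activated primary oxygen), which does not touch the stereocentre and at low temperature should outrun imide formation with the neighbouring ester.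

Step 3
Reactants: 8 2-[(4R)-4-tert-butyl-4,5-dihydrooxazol-2-yl]-3-(methoxycarbonyl)-6,7,8-trimethoxynaphthalene
Product: 9 2-[(4R)-4-tert-butyl-4,5-dihydrooxazol-2-yl]-3-(hydroxymethyl)-6,7,8-trimethoxynaphthalene
Conditions: LiAlH4, THF, 0 °C; Rochelle salt work-up
Reagents that add atoms: none
Why: Hydride reduction of the aryl ester to the primary alcohol should be chemoselective because 2-oxazolines are inert to LiAlH4 at 0 °C.

Step 4
Reactants: 9 2-[(4R)-4-tert-butyl-4,5-dihydrooxazol-2-yl]-3-(hydroxymethyl)-6,7,8-trimethoxynaphthalene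
Product: 10 2-[(4R)-4-tert-butyl-4,5-dihydrooxazol-2-yl]-3-[(tert-butyldiphenylsilyloxy)methyl]-6,7,8-trimethoxynaphthalene
Conditions: TBDPSCl, imidazole, DMF, rt
Reagents that add atoms: tert-butyl(chloro)diphenylsilane (TBDPSCl), CC(C)(C)[Si](Cl)(c1ccccc1)c1ccccc1
Why: Standard silylation of a primary alcohol; the TBDPS ether coordinates lithium poorly and should survive aryllithium, MeOTf and aqueous oxalic acid.

Step 5
Reactants: 10 2-[(4R)-4-tert-butyl-4,5-dihydrooxazol-2-yl]-3-[(tert-butyldiphenylsilyloxy)methyl]-6,7,8-trimethoxynaphthalene; 11 4-bromo-1,2-dimethoxybenzene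
Product: 15 (4R)-4-tert-butyl-2-[(1R,2S)-3-[(tert-butyldiphenylsilyloxy)methyl]-1-(3,4-dimethoxyphenyl)-6,7,8-trimethoxy-1,2-dihydronaphthalen-2-yl]-4,5-dihydrooxazole, via aryllithium 12 (not isolated), via lithium azaenolate 13 (not isolated), via cis epimer 14 (not isolated)
Conditions: 11, t-BuLi (2 equiv per 11), THF, −78 °C; add 10, −78 → −30 °C; MeOH, −78 °C → rt; NaOMe (cat.), THF/MeOH, rt, under Ar
Reagents that add atoms: none
Why: The aryllithium 12 binds to the oxazoline nitrogen, which the bulkier C3 substituent turns towards C1-H, and hands its aryl group to C1 through a six-membered Li-N=C-C2=C1 array to give the extended azaenolate 13, which methanol protonates at C2. The closest known reaction type is the auxiliary-controlled dearomatising conjugate addition of organolithium reagents to chiral 2-naphthyloxazolines. No ring is closed; ring B loses its aromaticity while ring A keeps it, and the untouched C3=C4 bond becomes the styrene alkene of the target. C1 is controlled by the (4R)-tert-butyl group, which keeps the nitrogen-bound lithium and thus the incoming aryl group on the opposite face of the naphthalene (1R). C2 is controlled by C1: kinetic protonation anti to the pseudoaxial aryl group should give the cis epimer 14, and catalytic methoxide then equilibrates it through the same azaenolate to the trans-diaxial 15, which avoids both the peri contact between the C1 aryl group and the C8 methoxy group and the allylic strain between the C2 and C3 substituents. The step needs attack at C1 rather than at C3, C4, the C=N bond or the C3 CH2 protons, which is secured by the single acceptor on C2, by the absence of a methoxy group ortho to it (no substitution pathway), by donation into C1 from the 7-methoxy group only, and by the low basicity of an aryllithium towards a CH2 group that bears a poorly coordinating silyl ether.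

Step 6
Reactants: 15 (4R)-4-tert-butyl-2-[(1R,2S)-3-[(tert-butyldiphenylsilyloxy)methyl]-1-(3,4-dimethoxyphenyl)-6,7,8-trimethoxy-1,2-dihydronaphthalen-2-yl]-4,5-dihydrooxazole
Product: 18 (1R,2S)-3-[(tert-butyldiphenylsilyloxy)methyl]-1-(3,4-dimethoxyphenyl)-6,7,8-trimethoxy-1,2-dihydronaphthalene-2-carbaldehyde, via oxazolinium triflate 16 (not isolated), via oxazolidine 17 (not isolated)
Conditions: MeOTf, CH2Cl2, rt; NaBH4, THF/MeOH 4:1, 0 °C; oxalic acid, THF/H2O 4:1, rt
Reagents that add atoms: water, O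
Why: This is the standard three-stage unmasking of an oxazoline to an aldehyde (N-methylation, borohydride reduction to the oxazolidine, mild hydrolysis of the N,O-acetal), and C2 already holds its thermodynamic trans configuration.

Step 7
Reactants: 18 (1R,2S)-3-[(tert-butyldiphenylsilyloxy)methyl]-1-(3,4-dimethoxyphenyl)-6,7,8-trimethoxy-1,2-dihydronaphthalene-2-carbaldehyde
Product: 19 [(1R,2S)-3-[(tert-butyldiphenylsilyloxy)methyl]-1-(3,4-dimethoxyphenyl)-6,7,8-trimethoxy-1,2-dihydronaphthalen-2-yl]methanol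
Conditions: NaBH4, THF/MeOH, 0 °C, directly on freshly made 18
Reagents that add atoms: none
Why: Fast 1,2-reduction of the aldehyde by borohydride removes the acidifying group on C2 before epimerisation or alkene migration can set in.

Step 8
Reactants: 19 [(1R,2S)-3-[(tert-butyldiphenylsilyloxy)methyl]-1-(3,4-dimethoxyphenyl)-6,7,8-trimethoxy-1,2-dihydronaphthalen-2-yl]methanol
Product: 20 [(1R,2S)-1-(3,4-dimethoxyphenyl)-3-(hydroxymethyl)-6,7,8-trimethoxy-1,2-dihydronaphthalen-2-yl]methanol (target)
Conditions: TBAF, THF, rt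
Reagents that add atoms: none
Why: Fluoride-mediated desilylation avoids acid, to which the electron-rich cinnamyl-type alcohol at C3 would be sensitive, and touches neither stereocentre.

Compound list
1 | 2-bromo-3,4,5-trimethoxybenzaldehyde | O=Cc1cc(OC)c(OC)c(OC)c1Br | starting material
2 | monomethyl itaconate | C=C(CC(=O)OC)C(=O)O | starting material
3 | (E)-2-[(2-formyl-4,5,6-trimethoxyphenyl)methylidene]butanedioic acid 4-methyl ester | O=C(O)/C(CC(=O)OC)=C/c1c(C=O)cc(OC)c(OC)c1OC | intermediate
4 | 6,7,8-trimethoxy-3-(methoxycarbonyl)naphthalene-2-carboxylic acid | COC(=O)c1cc2cc(OC)c(OC)c(OC)c2cc1C(=O)O | intermediate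
5 | (R)-tert-leucinol, (2R)-2-amino-3,3-dimethylbutan-1-ol | CC(C)(C)[C@@H](N)CO | starting material
6 | acyl fluoride of 4 | COC(=O)c1cc2cc(OC)c(OC)c(OC)c2cc1C(F)=O | intermediate
7 | N-[(2R)-1-hydroxy-3,3-dimethylbutan-2-yl] amide of 4 | COC(=O)c1cc2cc(OC)c(OC)c(OC)c2cc1C(=O)N[C@@H](CO)C(C)(C)C | intermediate
8 | C2 (4R)-tert-butyloxazoline, C3 methyl ester naphthalene | COC(=O)c1cc2cc(OC)c(OC)c(OC)c2cc1C1=N[C@H](C(C)(C)C)CO1 | intermediate
9 | C2 (4R)-tert-butyloxazoline, C3 hydroxymethyl naphthalene | OCc1cc2cc(OC)c(OC)c(OC)c2cc1C1=N[C@H](C(C)(C)C)CO1 | intermediate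
10 | C2 (4R)-tert-butyloxazoline, C3 CH2OTBDPS naphthalene | CC(C)(C)[Si](OCc1cc2cc(OC)c(OC)c(OC)c2cc1C1=N[C@H](C(C)(C)C)CO1)(c1ccccc1)c1ccccc1 | intermediate
11 | 4-bromo-1,2-dimethoxybenzene | COc1ccc(Br)cc1OC | starting material
12 | 3,4-dimethoxyphenyllithium | [Li]c1ccc(OC)c(OC)c1 | intermediate
13 | N-lithio ketene N,O-acetal (azaenolate), C1 configured as in 15 | COc1ccc([C@@H]2c3c(cc(OC)c(OC)c3OC)C=C(CO[Si](c3ccccc3)(c3ccccc3)C(C)(C)C)C2=C2OC[C@@H](C(C)(C)C)N2[Li])cc1OC | intermediate
14 | (1R,2R) cis epimer of 15 | COc1ccc([C@@H]2c3c(cc(OC)c(OC)c3OC)C=C(CO[Si](c3ccccc3)(c3ccccc3)C(C)(C)C)[C@@H]2C2=N[C@H](C(C)(C)C)CO2)cc1OC | intermediate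
15 | (1R,2S) trans 1-aryl-1,2-dihydronaphthalene with C2 (4R)-oxazoline | COc1ccc([C@@H]2c3c(cc(OC)c(OC)c3OC)C=C(CO[Si](c3ccccc3)(c3ccccc3)C(C)(C)C)[C@H]2C2=N[C@H](C(C)(C)C)CO2)cc1OC | intermediate
16 | N-methyloxazolinium triflate of 15 | COc1ccc([C@@H]2c3c(cc(OC)c(OC)c3OC)C=C(CO[Si](c3ccccc3)(c3ccccc3)C(C)(C)C)[C@H]2C2=[N+](C)[C@H](C(C)(C)C)CO2)cc1OC.[O-]S(=O)(=O)C(F)(F)F | intermediate
17 | N-methyloxazolidine (aminal carbon undefined) | COc1ccc([C@@H]2c3c(cc(OC)c(OC)c3OC)C=C(CO[Si](c3ccccc3)(c3ccccc3)C(C)(C)C)[C@H]2C2N(C)[C@H](C(C)(C)C)CO2)cc1OC | intermediate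
18 | (1R,2S) 2-carbaldehyde | COc1ccc([C@@H]2c3c(cc(OC)c(OC)c3OC)C=C(CO[Si](c3ccccc3)(c3ccccc3)C(C)(C)C)[C@H]2C=O)cc1OC | intermediate
19 | (1R,2S) C2 CH2OH, C3 CH2OTBDPS | COc1ccc([C@@H]2c3c(cc(OC)c(OC)c3OC)C=C(CO[Si](c3ccccc3)(c3ccccc3)C(C)(C)C)[C@H]2CO)cc1OC | intermediate
20 | [(1R,2S)-1-(3,4-dimethoxyphenyl)-3-(hydroxymethyl)-6,7,8-trimethoxy-1,2-dihydronaphthalen-2-yl]methanol | COc1ccc([C@@H]2c3c(cc(OC)c(OC)c3OC)C=C(CO)[C@H]2CO)cc1OC | target

Total step count: 8. Longest linear sequence: 8 steps (1 → 4 → 8 → 9 → 10 → 15 → 18 → 19 → 20).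

Steps most likely to fail

Step 5.
- What may go wrong: The peri C8 methoxy group may slow attack at C1 so far that lateral lithiation at the C3 CH2 group takes over. Facial selectivity may be low. The methoxide equilibration may move the alkene into conjugation with the oxazoline.
- Fallback, from 10 back to 18: control by an external chiral ligand on a smaller and more electrophilic acceptor replaces control by the auxiliary. The oxazoline of 10 is unmasked with MeOTf, then NaBH4, then aqueous oxalic acid, through the oxazolinium triflate F1 and the oxazolidine F2, to the naphthalene-2-carbaldehyde F3. Condensation with 2,6-diisopropylaniline (TsOH cat., toluene, MS) gives the aldimine F4. The aryllithium 12 is added in toluene at −78 °C in the presence of the C2-symmetric diether 1,2-dimethoxy-1,2-diphenylethane, using the enantiomer that delivers 1R. Protonation gives the dihydronaphthalene aldimine F5, and buffered aqueous AcOH/NaOAc hydrolysis gives 18.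

Step 1.
- What may go wrong: Insertion of a 1,1-disubstituted alkene at a di-ortho-substituted aryl bromide may be slow. The amine may then isomerise the itaconate to the unreactive mesaconate, or protodebromination may take over.
- Fallback, from 1 back to 3: an olefination replaces the palladium step. Compound 1 is converted with HC(OMe)3 and TsOH (cat.) in MeOH into the bromo acetal F6. Br/Li exchange (n-BuLi, THF, −78 °C) and DMF give the acetal aldehyde F7. The phosphonosuccinate F8 is made from tert-butyl diethylphosphonoacetate and methyl bromoacetate (NaH, THF). A Horner–Wadsworth–Emmons reaction of F7 with F8 (NaH, THF) gives the (E)-arylidene succinate F9. TFA in wet CH2Cl2 cleaves the acetal and the tert-butyl ester to give 3, which DBU closes to 4 as in step 1.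

Step 6.
- What may go wrong: The C2–H of the β,γ-unsaturated aldehyde is doubly activated. Enolisation during the acidic hydrolysis may erode the C2 configuration, shift the alkene into conjugation, or open the way to aromatisation by air.
- Fallback, from 15 back to 19: the aldehyde level is bypassed. TFA, H2O and Na2SO4 in THF at rt open the oxazoline to the amino ester F10. Ac2O in pyridine blocks O-to-N acyl shift and gives the N-acetyl amino ester F11. LiAlH4 in THF at 0 °C reduces the ester directly to 19.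

Further compounds
F1 | step 5 | N-methyloxazolinium triflate of 10 | CC(C)(C)[Si](OCc1cc2cc(OC)c(OC)c(OC)c2cc1C1=[N+](C)[C@H](C(C)(C)C)CO1)(c1ccccc1)c1ccccc1.[O-]S(=O)(=O)C(F)(F)F
F2 | step 5 | N-methyloxazolidine of the naphthalene (aminal carbon undefined) | CC(C)(C)[Si](OCc1cc2cc(OC)c(OC)c(OC)c2cc1C1N(C)[C@H](C(C)(C)C)CO1)(c1ccccc1)c1ccccc1
F3 | step 5 | 3-[(tert-butyldiphenylsilyloxy)methyl]-6,7,8-trimethoxynaphthalene-2-carbaldehyde | CC(C)(C)[Si](OCc1cc2cc(OC)c(OC)c(OC)c2cc1C=O)(c1ccccc1)c1ccccc1
F4 | step 5 | (E)-N-(2,6-diisopropylphenyl) aldimine of F3 | CC(C)(C)[Si](OCc1cc2cc(OC)c(OC)c(OC)c2cc1/C=N/c1c(C(C)C)cccc1C(C)C)(c1ccccc1)c1ccccc1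
F5 | step 5 | (1R,2S)-1-aryl-1,2-dihydronaphthalene-2-carbaldehyde N-(2,6-diisopropylphenyl) imine | COc1ccc([C@@H]2c3c(cc(OC)c(OC)c3OC)C=C(CO[Si](c3ccccc3)(c3ccccc3)C(C)(C)C)[C@H]2/C=N/c2c(C(C)C)cccc2C(C)C)cc1OC
F6 | step 1 | 2-bromo-1-(dimethoxymethyl)-3,4,5-trimethoxybenzene | COC(OC)c1cc(OC)c(OC)c(OC)c1Br
F7 | step 1 | 2-(dimethoxymethyl)-4,5,6-trimethoxybenzaldehyde | COC(OC)c1cc(OC)c(OC)c(OC)c1C=O
F8 | step 1 | 1-tert-butyl 4-methyl 2-(diethoxyphosphoryl)butanedioate | CCOP(=O)(OCC)C(CC(=O)OC)C(=O)OC(C)(C)C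
F9 | step 1 | 1-tert-butyl 4-methyl (E)-2-{[2-(dimethoxymethyl)-4,5,6-trimethoxyphenyl]methylidene}butanedioate | COC(=O)C/C(C(=O)OC(C)(C)C)=C\c1c(C(OC)OC)cc(OC)c(OC)c1OC
F10 | step 6 | (2R)-2-amino-3,3-dimethylbutyl (1R,2S)-dihydronaphthalene-2-carboxylate | COc1ccc([C@@H]2c3c(cc(OC)c(OC)c3OC)C=C(CO[Si](c3ccccc3)(c3ccccc3)C(C)(C)C)[C@H]2C(=O)OC[C@H](N)C(C)(C)C)cc1OC
F11 | step 6 | (2R)-2-acetamido-3,3-dimethylbutyl (1R,2S)-dihydronaphthalene-2-carboxylate | COc1ccc([C@@H]2c3c(cc(OC)c(OC)c3OC)C=C(CO[Si](c3ccccc3)(c3ccccc3)C(C)(C)C)[C@H]2C(=O)OC[C@H](NC(C)=O)C(C)(C)C)cc1OC
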